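**Retrosynthetic overview**

- The last C–C bond is C2 of flavanone unit 1 (the 5,7-dihydroxy unit) to the central aryl ring, made by ligand-controlled asymmetric conjugate addition of an arylboronic acid to 5,7-bis(benzyloxy)chromone; four benzyl ethers are then removed.
- The strategy rests on C6 of ring A of flavanone unit 2 (the 6-aryloxy unit). This carbon holds the diaryl ether oxygen and sits between the oxygenated C5 and C7, so it is the middle carbon of a 1,3-dicarbonyl C5–C6–C7 unit. The ArO–C6 bond is therefore made as a phenol O-alkylation at an sp3 carbon, and ring A (C4a–C5–C6–C7–C8–C8a) is folded around it by an intramolecular Claisen condensation.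
- The Claisen substrate is a 2-aryl-2,3-dihydropyran-4-one (future ring C of unit 2, O1–C8a bond already in place) carrying the aryloxy keto ester chain. It comes from gamma-addition of the keto ester dianion to a 4-methoxy-5,6-dihydropyran-2-one, followed by acid transposition.
- That lactone, with C2 of unit 2, comes from a catalytic asymmetric vinylogous Mukaiyama aldol of Chan's diene with 4-(benzyloxy)benzaldehyde.
- Ring order: lactone, then ring C of unit 2, then ring A of unit 2; rings A and C of unit 1 are made separately as a chromone and joined last.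

Key step: step 8

Assumptions: both stereocenters of the target are (S). The facial sense of the BINOL–titanium aldol catalyst and of the PyOX–palladium catalyst is assigned by analogy with simple aryl aldehydes and chromones; the antipodal ligand would be used if the sense proved opposite.

**Route**

Step 1
Reactants: 1 methyl acetoacetate
Product: 2 methyl 3-(trimethylsilyloxy)but-2-enoate
Conditions: TMSCl, Et3N, hexane, rt
Reagents that add atoms: chlorotrimethylsilane, C[Si](C)(C)Cl
Why: O-silylation of the enolized beta-keto ester (silyl enol ether formation) is routine and masks the ketone for the second enolization.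

Step 2
Reactants: 2 methyl 3-(trimethylsilyloxy)but-2-enoate
Product: 3 1-methoxy-1,3-bis(trimethylsilyloxy)buta-1,3-diene
Conditions: LiN(iPr)2, THF, −78 °C; then TMSCl, −78 to 0 °C
Reagents that add atoms: chlorotrimethylsilane, C[Si](C)(C)Cl
Why: Gamma-deprotonation of the silyloxy crotonate and O-silylation of the ester dienolate gives Chan's diene, a standard second enol silylation.

Step 3
Reactants: 3 1-methoxy-1,3-bis(trimethylsilyloxy)buta-1,3-diene; 4 4-(benzyloxy)benzaldehyde
Product: 6 methyl (S)-5-[4-(benzyloxy)phenyl]-5-hydroxy-3-oxopentanoate, via bis-silylated aldol adduct 5 (not isolated)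
Conditions: Ti(OiPr)4 (8 mol%), (S)-BINOL (8 mol%), 4 Å MS, THF, −78 °C to rt; then 10% aq. citric acid, THF, 0 °C
Reagents that add atoms: none
Why: Catalytic asymmetric vinylogous Mukaiyama aldol, in which the chiral titanium BINOLate activates the aldehyde and the diene terminus attacks one enantiotopic face to set the (S) carbinol (future C2 of unit 2) under catalyst control; mild acid then removes the silyl groups without ionizing the electron-rich benzylic alcohol.

Step 4
Reactants: 6 methyl (S)-5-[4-(benzyloxy)phenyl]-5-hydroxy-3-oxopentanoate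
Product: 7 (S)-6-[4-(benzyloxy)phenyl]oxane-2,4-dione
Conditions: K2CO3, MeOH, rt; then 1 M HCl, 0 °C
Reagents that add atoms: none
Why: Base-mediated lactonization (6-exo-trig transesterification of the delta-hydroxyl onto the methyl ester) is driven by formation of the stabilized dione enolate and leaves the carbinol C–O bond untouched.

Step 5
Reactants: 7 (S)-6-[4-(benzyloxy)phenyl]oxane-2,4-dione
Product: 8 (S)-6-[4-(benzyloxy)phenyl]-4-methoxy-5,6-dihydro-2H-pyran-2-one
Conditions: Me2SO4, K2CO3, acetone, rt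
Reagents that add atoms: dimethyl sulfate, COS(=O)(=O)OC
Why: O-methylation of the cyclic beta-keto lactone enolate (as in kavalactone syntheses) gives the vinylogous carbonate, which removes the acidic C3 protons and leaves the lactone carbonyl as the only electrophilic site.

Step 6
Reactants: 9 4-bromophenol; 10 ethyl 2-chloro-3-oxobutanoate
Product: 11 ethyl 2-(4-bromophenoxy)-3-oxobutanoate
Conditions: K2CO3, acetone, 56 °C
Reagents that add atoms: none
Why: Williamson-type SN2 O-alkylation of the phenoxide by the doubly activated alpha-chloro keto ester makes the future diaryl ether C–O bond at an sp3 carbon.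

Step 7
Reactants: 8 (S)-6-[4-(benzyloxy)phenyl]-4-methoxy-5,6-dihydro-2H-pyran-2-one; 11 ethyl 2-(4-bromophenoxy)-3-oxobutanoate
Product: 14 ethyl 4-[(2S)-2-(4-benzyloxyphenyl)-4-oxo-2,3-dihydro-4H-pyran-6-yl]-2-(4-bromophenoxy)-3-oxobutanoate (mixture at the aryloxy carbon), via dilithio dianion 12 (not isolated), via lactol adduct 13 (not isolated)
Conditions: 11 (2.2 equiv), LiN(iPr)2 (2.0 equiv per 11), THF, −78 to 0 °C; then 8, −78 to −20 °C; then 1 M HCl, THF, 0 °C to rt
Reagents that add atoms: water, O (its oxygen becomes the C4 carbonyl oxygen of the dihydropyranone)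
Why: The 1,3-dicarbonyl dianion reacts at its gamma carbon with the lactone carbonyl (Claisen-type acylation arrested at the lactol), and dilute acid ionizes the lactol to a methoxy-stabilized oxocarbenium ion that takes up water at C4 and loses methanol (Stork–Danheiser-type transposition on a vinylogous lactone), the C2–O bond never being broken; amide base is used because an alkyllithium would exchange the aryl bromide.

Step 8
Reactants: 14 ethyl 4-[(2S)-2-(4-benzyloxyphenyl)-4-oxo-2,3-dihydro-4H-pyran-6-yl]-2-(4-bromophenoxy)-3-oxobutanoate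
Product: 15 (S)-2-[4-(benzyloxy)phenyl]-6-(4-bromophenoxy)-5,7-dihydroxychroman-4-one
Conditions: DBU (2 equiv), MeCN, 0 °C to rt; then aq. citric acid
Reagents that add atoms: none
Why: Proposed new method: DBU removes a proton from C8 (the CH2 between the C7 ketone and the enol-ether carbon C8a), and the resulting extended dienolate (C8=C8a–C4a=C4–O−) attacks the ester carbonyl C5 through C4a; loss of ethoxide and enolization at C5 and C7 give the aromatic 5,7-dihydroxy ring A of unit 2 with the aryloxy group already on C6. The closest known reaction type is the biomimetic Claisen (Dieckmann) cyclization of 3,5,7-triketo esters to acylphloroglucinols, here with the C4 and C8a carbonyls locked in a dihydropyranone and an aryloxy group next to the ester, which should make that ester more electrophilic. The carbocycle C4a–C5–C6–C7–C8–C8a closes in a 6-(enolexo)-exo-trig mode. No stereocenter is formed, and the (S) center at C2 is carried through because its C–O bond stays intact. The step needs C-acylation at C4a without deprotonation at C3 (E1cB opening of C2–O1 would racemize C2) and the 6- rather than 8-aryloxy pattern: the much higher acidity of the C8 and C6 protons and of the phenolic product keeps the amidine base away from C3, and the pre-formed O1–C8a bond allows only one ring to form. Pyrone formation is excluded because O1 is already alkylated, and the competing aldol of C6 onto C4 cannot aromatize and so should remain reversible.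

Step 9
Reactants: 15 (S)-2-[4-(benzyloxy)phenyl]-6-(4-bromophenoxy)-5,7-dihydroxychroman-4-one
Product: 16 (S)-7-(benzyloxy)-2-[4-(benzyloxy)phenyl]-6-(4-bromophenoxy)-5-hydroxychroman-4-one
Conditions: BnOH, PPh3, DIAD, THF, 0 °C to rt
Reagents that add atoms: benzyl alcohol, OCc1ccccc1
Why: Mitsunobu etherification selects the 7-hydroxyl, the most acidic phenol (para to the carbonyl), while the 5-hydroxyl is held in a hydrogen bond to C4=O, and the near-neutral conditions avoid the base-induced chalcone opening that would racemize C2.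

Step 10
Reactants: 16 (S)-7-(benzyloxy)-2-[4-(benzyloxy)phenyl]-6-(4-bromophenoxy)-5-hydroxychroman-4-one
Product: 17 (S)-[4-({7-(benzyloxy)-2-[4-(benzyloxy)phenyl]-5-hydroxy-4-oxochroman-6-yl}oxy)phenyl]boronic acid
Conditions: B2(OH)4, (XPhos)Pd(2'-aminobiphenyl-2-yl)Cl (second-generation XPhos palladacycle, cat.), XPhos, KOAc, EtOH, 80 °C; then aq. NH4Cl
Reagents that add atoms: tetrahydroxydiboron, OB(O)B(O)O
Why: Palladium-catalysed Miyaura-type borylation of the aryl bromide with tetrahydroxydiboron gives the boronic acid directly under weakly basic acetate conditions that ketone, chelated phenol and benzyl ethers should tolerate.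

Step 11
Reactants: 18 2',4',6'-trihydroxyacetophenone
Product: 19 1-[2,4-bis(benzyloxy)-6-hydroxyphenyl]ethanone
Conditions: BnBr (2.1 equiv), K2CO3, DMF, rt
Reagents that add atoms: benzyl bromide, BrCc1ccccc1
Why: Williamson benzylation takes the para and one ortho hydroxyl, and the remaining ortho hydroxyl is protected from alkylation by its hydrogen bond to the acetyl group.

Step 12
Reactants: 19 1-[2,4-bis(benzyloxy)-6-hydroxyphenyl]ethanone
Product: 20 (E)-1-[2,4-bis(benzyloxy)-6-hydroxyphenyl]-3-(dimethylamino)prop-2-en-1-one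
Conditions: DMF dimethyl acetal, toluene, 95 °C
Reagents that add atoms: N,N-dimethylformamide dimethyl acetal, COC(OC)N(C)C
Why: Condensation of the methyl ketone with the amide acetal is the standard enaminone formation and supplies the C2 carbon of the chromone.

Step 13
Reactants: 20 (E)-1-[2,4-bis(benzyloxy)-6-hydroxyphenyl]-3-(dimethylamino)prop-2-en-1-one
Product: 21 5,7-bis(benzyloxy)-4H-chromen-4-one
Conditions: conc. HCl, CH2Cl2, 40 °C
Reagents that add atoms: none
Why: Acid-promoted addition of the free phenol to the enaminone beta carbon and loss of dimethylamine (addition–elimination cyclization) closes the chromone ring.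

Step 14
Reactants: 17 (S)-[4-({7-(benzyloxy)-2-[4-(benzyloxy)phenyl]-5-hydroxy-4-oxochroman-6-yl}oxy)phenyl]boronic acid; 21 5,7-bis(benzyloxy)-4H-chromen-4-one
Product: 22 (2S)-5,7-bis(benzyloxy)-2-[4-({(2S)-7-(benzyloxy)-2-[4-(benzyloxy)phenyl]-5-hydroxy-4-oxochroman-6-yl}oxy)phenyl]chroman-4-one
Conditions: Pd(OCOCF3)2 (10 mol%), (R)-t-BuPyOX (12 mol%), NH4PF6 (30 mol%), H2O (5 equiv), 21 (2 equiv), ClCH2CH2Cl, 60 °C
Reagents that add atoms: none
Why: Asymmetric conjugate addition by cationic divalent palladium–pyridinooxazoline catalysis (aryl transfer from boron, enantioselective insertion of the chromone C2=C3 bond, protonolysis by water) sets C2 of unit 1 as (S) under ligand control, the existing center being too remote to interfere, and the base-free medium keeps both flavanone rings closed.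

Step 15
Reactants: 22 (2S)-5,7-bis(benzyloxy)-2-[4-({(2S)-7-(benzyloxy)-2-[4-(benzyloxy)phenyl]-5-hydroxy-4-oxochroman-6-yl}oxy)phenyl]chroman-4-one
Product: 23 (2S)-5,7-dihydroxy-2-[4-({(2S)-5,7-dihydroxy-2-(4-hydroxyphenyl)-4-oxochroman-6-yl}oxy)phenyl]chroman-4-one (target CNP0184214.1)
Conditions: H2 (1 atm), Pd/C, EtOAc/MeOH, rt
Reagents that add atoms: none
Why: Neutral hydrogenolysis of the four benzyl aryl ethers over palladium on carbon should leave the diaryl ether, both ketones and both base-sensitive C2 centers unchanged.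

**Compound list**

1 | methyl acetoacetate | COC(=O)CC(C)=O | starting material
2 | methyl 3-(trimethylsilyloxy)but-2-enoate | COC(=O)C=C(C)O[Si](C)(C)C | intermediate
3 | 1-methoxy-1,3-bis(trimethylsilyloxy)buta-1,3-diene | COC(O[Si](C)(C)C)=CC(=C)O[Si](C)(C)C | intermediate
4 | 4-(benzyloxy)benzaldehyde | O=Cc1ccc(OCc2ccccc2)cc1 | starting material
5 | methyl (S)-5-[4-(benzyloxy)phenyl]-3,5-bis(trimethylsilyloxy)pent-2-enoate (silylated aldol adduct, not isolated) | COC(=O)C=C(O[Si](C)(C)C)C[C@@H](c1ccc(OCc2ccccc2)cc1)O[Si](C)(C)C | intermediate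
6 | methyl (S)-5-[4-(benzyloxy)phenyl]-5-hydroxy-3-oxopentanoate | COC(=O)CC(=O)C[C@@H](c1ccc(OCc2ccccc2)cc1)O | intermediate
7 | (S)-6-[4-(benzyloxy)phenyl]oxane-2,4-dione | O=C1CC(=O)O[C@H](c2ccc(OCc3ccccc3)cc2)C1 | intermediate
8 | (S)-6-[4-(benzyloxy)phenyl]-4-methoxy-5,6-dihydro-2H-pyran-2-one | COC1=CC(=O)O[C@H](c2ccc(OCc3ccccc3)cc2)C1 | intermediate
9 | 4-bromophenol | Oc1ccc(Br)cc1 | starting material
10 | ethyl 2-chloro-3-oxobutanoate | CCOC(=O)C(Cl)C(C)=O | starting material
11 | ethyl 2-(4-bromophenoxy)-3-oxobutanoate | CCOC(=O)C(Oc1ccc(Br)cc1)C(C)=O | intermediate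
12 | dilithio dianion of 11 (not isolated) | [Li+].[Li+].CCOC([O-])=C(Oc1ccc(Br)cc1)C([O-])=C | intermediate
13 | ethyl 4-[(6S)-6-(4-benzyloxyphenyl)-2-hydroxy-4-methoxy-5,6-dihydro-2H-pyran-2-yl]-2-(4-bromophenoxy)-3-oxobutanoate (lactol adduct, not isolated) | CCOC(=O)C(Oc1ccc(Br)cc1)C(=O)CC1(O)C=C(OC)C[C@@H](c2ccc(OCc3ccccc3)cc2)O1 | intermediate
14 | ethyl 4-[(2S)-2-(4-benzyloxyphenyl)-4-oxo-2,3-dihydro-4H-pyran-6-yl]-2-(4-bromophenoxy)-3-oxobutanoate | CCOC(=O)C(Oc1ccc(Br)cc1)C(=O)CC1=CC(=O)C[C@@H](c2ccc(OCc3ccccc3)cc2)O1 | intermediate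
15 | (S)-2-[4-(benzyloxy)phenyl]-6-(4-bromophenoxy)-5,7-dihydroxychroman-4-one | O=C1C[C@@H](c2ccc(OCc3ccccc3)cc2)Oc2cc(O)c(Oc3ccc(Br)cc3)c(O)c21 | intermediate
16 | (S)-7-(benzyloxy)-2-[4-(benzyloxy)phenyl]-6-(4-bromophenoxy)-5-hydroxychroman-4-one | O=C1C[C@@H](c2ccc(OCc3ccccc3)cc2)Oc2cc(OCc3ccccc3)c(Oc3ccc(Br)cc3)c(O)c21 | intermediate
17 | (S)-[4-({7-(benzyloxy)-2-[4-(benzyloxy)phenyl]-5-hydroxy-4-oxochroman-6-yl}oxy)phenyl]boronic acid | O=C1C[C@@H](c2ccc(OCc3ccccc3)cc2)Oc2cc(OCc3ccccc3)c(Oc3ccc(B(O)O)cc3)c(O)c21 | intermediate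
18 | 2',4',6'-trihydroxyacetophenone | CC(=O)c1c(O)cc(O)cc1O | starting material
19 | 1-[2,4-bis(benzyloxy)-6-hydroxyphenyl]ethanone | CC(=O)c1c(O)cc(OCc2ccccc2)cc1OCc1ccccc1 | intermediate
20 | (E)-1-[2,4-bis(benzyloxy)-6-hydroxyphenyl]-3-(dimethylamino)prop-2-en-1-one | CN(C)/C=C/C(=O)c1c(O)cc(OCc2ccccc2)cc1OCc1ccccc1 | intermediate
21 | 5,7-bis(benzyloxy)-4H-chromen-4-one | O=c1ccoc2cc(OCc3ccccc3)cc(OCc3ccccc3)c12 | intermediate
22 | (2S)-5,7-bis(benzyloxy)-2-[4-({(2S)-7-(benzyloxy)-2-[4-(benzyloxy)phenyl]-5-hydroxy-4-oxochroman-6-yl}oxy)phenyl]chroman-4-one | O=C1C[C@@H](c2ccc(Oc3c(OCc4ccccc4)cc4c(c3O)C(=O)C[C@@H](c3ccc(OCc5ccccc5)cc3)O4)cc2)Oc2cc(OCc3ccccc3)cc(OCc3ccccc3)c21 | intermediate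
23 | (2S)-5,7-dihydroxy-2-[4-({(2S)-5,7-dihydroxy-2-(4-hydroxyphenyl)-4-oxochroman-6-yl}oxy)phenyl]chroman-4-one | O=C1C[C@@H](c2ccc(Oc3c(O)cc4c(c3O)C(=O)C[C@@H](c3ccc(O)cc3)O4)cc2)Oc2cc(O)cc(O)c21 | target

**Totals**

Total step count: 15. Longest linear sequence: 11 steps (steps 1–5, 7–10, 14, 15).

**Steps most likely to fail**

1. Step 8 (Proposed new method). The C-acylation may stall if the base removes the C6 proton instead, which ties the ester up as its own enolate. The keto ester may fragment by retro-Claisen cleavage. Deprotonation at C3 may open the C2–O1 bond and erode the enantiopurity.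
 Fallback, known chemistry only, setting out from 19 and coming back at 16: the diaryl ether is made on an intact arene and unit 2 is then assembled in the same way as unit 1.
 - Elbs persulfate oxidation of 19 (K2S2O8, aq. NaOH/pyridine, then acid hydrolysis of the aryl sulfate) should place a hydroxyl para to the free phenol, giving 1-[2,4-bis(benzyloxy)-3,6-dihydroxyphenyl]ethanone F1.
 - Copper-catalysed Ullmann etherification of its non-chelated hydroxyl with 1-bromo-4-iodobenzene (CuI, picolinic acid, K3PO4, DMSO) should give 1-[2,4-bis(benzyloxy)-3-(4-bromophenoxy)-6-hydroxyphenyl]ethanone F2.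
 - DMF dimethyl acetal should convert this into (E)-1-[2,4-bis(benzyloxy)-3-(4-bromophenoxy)-6-hydroxyphenyl]-3-(dimethylamino)prop-2-en-1-one F3, and HCl should close 5,7-bis(benzyloxy)-6-(4-bromophenoxy)-4H-chromen-4-one F4. Here O1 can only come from the single free phenol, so the aryloxy group must sit at C6.
 - Asymmetric conjugate addition of [4-(benzyloxy)phenyl]boronic acid under the conditions of step 14 should give (S)-5,7-bis(benzyloxy)-2-[4-(benzyloxy)phenyl]-6-(4-bromophenoxy)chroman-4-one F5.
 - Chelation-assisted removal of the 5-O-benzyl group with MgBr2·OEt2 should return 16.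

2. Step 7. Addition to the deactivated vinylogous-carbonate carbonyl may be slow. The dianion may instead deprotonate C5 of the lactone (followed by beta-elimination and ring opening), add in a conjugate addition–elimination at C4, or be quenched by proton transfer from the ring-opened adduct.
 Fallback, setting out from 8 and coming back at 14: the electrophile is changed from the lactone to an open-chain Weinreb amide, whose chelated tetrahedral intermediate suppresses proton transfer and double addition.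
 - Opening 8 with Me2AlN(OMe)Me (from AlMe3 and N,O-dimethylhydroxylamine hydrochloride) should give (S,E)-5-[4-(benzyloxy)phenyl]-5-hydroxy-N,3-dimethoxy-N-methylpent-2-enamide F6.
 - Silylation (TBSCl, imidazole) should give (S,E)-5-[4-(benzyloxy)phenyl]-5-(tert-butyldimethylsilyloxy)-N,3-dimethoxy-N-methylpent-2-enamide F7.
 - Acylation of dianion 12 by this amide should give ethyl (9S,6E)-9-[4-(benzyloxy)phenyl]-2-(4-bromophenoxy)-9-(tert-butyldimethylsilyloxy)-7-methoxy-3,5-dioxonon-6-enoate F8.
 - HF·pyridine followed by dilute acid should remove the silyl group, close the freed hydroxyl onto the C5 ketone and expel methanol, giving 14.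

3. Step 14. Aryl transfer to the electron-rich 5,7-dialkoxychromone may be slow, so that protodeboronation of the advanced boronic acid wins, or facial control by the ligand may be incomplete.
 Fallback, setting out from 16 and 19 and coming back at 22: ring C of unit 1 is closed by an organocatalytic oxa-Michael addition instead of a metal-mediated aryl transfer.
 - Palladium-catalysed formylation of 16 (Pd(OAc)2, 1,4-bis(diphenylphosphino)butane, N-formylsaccharin, Et3SiH, Na2CO3, DMF) should give (S)-4-({7-(benzyloxy)-2-[4-(benzyloxy)phenyl]-5-hydroxy-4-oxochroman-6-yl}oxy)benzaldehyde F9.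
 - C-acylation of the lithium dianion of 19 (LiN(SiMe3)2, then di-tert-butyl dicarbonate) should give tert-butyl 3-[2,4-bis(benzyloxy)-6-hydroxyphenyl]-3-oxopropanoate F10.
 - Knoevenagel condensation of the two (piperidinium acetate, toluene, 4 Å MS) should give tert-butyl 2-[2,4-bis(benzyloxy)-6-hydroxybenzoyl]-3-[4-({(2S)-7-(benzyloxy)-2-[4-(benzyloxy)phenyl]-5-hydroxy-4-oxochroman-6-yl}oxy)phenyl]prop-2-enoate F11.
 - The quinine- or quinidine-derived bifunctional thiourea that favors the (2S) product should cyclize it to tert-butyl (2S)-5,7-bis(benzyloxy)-2-[4-({(2S)-7-(benzyloxy)-2-[4-(benzyloxy)phenyl]-5-hydroxy-4-oxochroman-6-yl}oxy)phenyl]-4-oxochroman-3-carboxylate F12.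
 - Warming with TsOH should cleave the tert-butyl ester and decarboxylate, giving 22.

**Further compounds**

F1 | step 8 | 1-[2,4-bis(benzyloxy)-3,6-dihydroxyphenyl]ethanone | CC(=O)c1c(O)cc(OCc2ccccc2)c(O)c1OCc1ccccc1
F2 | step 8 | 1-[2,4-bis(benzyloxy)-3-(4-bromophenoxy)-6-hydroxyphenyl]ethanone | CC(=O)c1c(O)cc(OCc2ccccc2)c(Oc2ccc(Br)cc2)c1OCc1ccccc1
F3 | step 8 | (E)-1-[2,4-bis(benzyloxy)-3-(4-bromophenoxy)-6-hydroxyphenyl]-3-(dimethylamino)prop-2-en-1-one | CN(C)/C=C/C(=O)c1c(O)cc(OCc2ccccc2)c(Oc2ccc(Br)cc2)c1OCc1ccccc1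
F4 | step 8 | 5,7-bis(benzyloxy)-6-(4-bromophenoxy)-4H-chromen-4-one | O=c1ccoc2cc(OCc3ccccc3)c(Oc3ccc(Br)cc3)c(OCc3ccccc3)c12
F5 | step 8 | (S)-5,7-bis(benzyloxy)-2-[4-(benzyloxy)phenyl]-6-(4-bromophenoxy)chroman-4-one | O=C1C[C@@H](c2ccc(OCc3ccccc3)cc2)Oc2cc(OCc3ccccc3)c(Oc3ccc(Br)cc3)c(OCc3ccccc3)c21
F6 | step 7 | (S,E)-5-[4-(benzyloxy)phenyl]-5-hydroxy-N,3-dimethoxy-N-methylpent-2-enamide | CON(C)C(=O)/C=C(/OC)C[C@@H](c1ccc(OCc2ccccc2)cc1)O
F7 | step 7 | (S,E)-5-[4-(benzyloxy)phenyl]-5-(tert-butyldimethylsilyloxy)-N,3-dimethoxy-N-methylpent-2-enamide | CON(C)C(=O)/C=C(/OC)C[C@@H](c1ccc(OCc2ccccc2)cc1)O[Si](C)(C)C(C)(C)C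
F8 | step 7 | ethyl (9S,6E)-9-[4-(benzyloxy)phenyl]-2-(4-bromophenoxy)-9-(tert-butyldimethylsilyloxy)-7-methoxy-3,5-dioxonon-6-enoate | CCOC(=O)C(Oc1ccc(Br)cc1)C(=O)CC(=O)/C=C(/OC)C[C@@H](c1ccc(OCc2ccccc2)cc1)O[Si](C)(C)C(C)(C)C
F9 | step 14 | (S)-4-({7-(benzyloxy)-2-[4-(benzyloxy)phenyl]-5-hydroxy-4-oxochroman-6-yl}oxy)benzaldehyde | O=Cc1ccc(Oc2c(OCc3ccccc3)cc3c(c2O)C(=O)C[C@@H](c2ccc(OCc4ccccc4)cc2)O3)cc1
F10 | step 14 | tert-butyl 3-[2,4-bis(benzyloxy)-6-hydroxyphenyl]-3-oxopropanoate | CC(C)(C)OC(=O)CC(=O)c1c(O)cc(OCc2ccccc2)cc1OCc1ccccc1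
F11 | step 14 | tert-butyl 2-[2,4-bis(benzyloxy)-6-hydroxybenzoyl]-3-[4-({(2S)-7-(benzyloxy)-2-[4-(benzyloxy)phenyl]-5-hydroxy-4-oxochroman-6-yl}oxy)phenyl]prop-2-enoate | CC(C)(C)OC(=O)C(=Cc1ccc(Oc2c(OCc3ccccc3)cc3c(c2O)C(=O)C[C@@H](c2ccc(OCc4ccccc4)cc2)O3)cc1)C(=O)c1c(O)cc(OCc2ccccc2)cc1OCc1ccccc1
F12 | step 14 | tert-butyl (2S)-5,7-bis(benzyloxy)-2-[4-({(2S)-7-(benzyloxy)-2-[4-(benzyloxy)phenyl]-5-hydroxy-4-oxochroman-6-yl}oxy)phenyl]-4-oxochroman-3-carboxylate | CC(C)(C)OC(=O)C1C(=O)c2c(OCc3ccccc3)cc(OCc3ccccc3)cc2O[C@@H]1c1ccc(Oc2c(OCc3ccccc3)cc3c(c2O)C(=O)C[C@@H](c2ccc(OCc4ccccc4)cc2)O3)cc1
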